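**Plan**
- Retrosynthesis: the benzyl ester O–CH2Ph bond is cut first. Next, in one operation, the two aryl–alkyl bonds C2(ring A)–heptyl and C2(ring B)–heptyl are cut. Then the depside ester bond between the ring A carbonyl carbon and the C4 oxygen of ring B, and last the C1–carboxyl bond of ring B.
- Enabling feature: ring A (the 4,6-dimethoxybenzoyl ring) and ring B (the 6-methoxybenzoic acid ring) bear the same unbranched C7 chain at C2, in each ring next to the carbon that holds the carboxyl carbon. Two C–Br bonds at these positions can therefore be alkylated by one organozinc reagent without distinguishing them.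
- Forward: both benzene rings are bought and none is built. Ring B gains its carboxyl carbon by lithiation between Br and OMe, the ring A acid is joined to the ring B phenol as the aryl ester, both heptyl chains are attached together, and hydrogenolysis frees the acid.
- Stereochemistry: the target has no stereocentre and no stereogenic double bond, so nothing has to be set.

Key step: step 7

Remark: heptylzinc bromide is drawn as the simple monomer; in THF it is present as its LiCl adduct.

**Route**

Step 1
Reactants: 1 2-bromo-4,6-dimethoxybenzaldehyde
Product: 2 2-bromo-4,6-dimethoxybenzoic acid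
Conditions: NaClO2, NaH2PO4, 2-methyl-2-butene (excess), t-BuOH/H2O, 0 °C to rt
Reagents that add atoms: sodium chlorite, [Na+].[O-]Cl=O
Why: Pinnick oxidation takes the hindered aryl aldehyde to the acid under buffered conditions that spare the aryl bromide and the methyl ethers, the alkene trapping HOCl before it can chlorinate the electron-rich ring.

Step 2
Reactants: 3 3-bromo-5-methoxyphenol
Product: 4 (3-bromo-5-methoxyphenoxy)tri(propan-2-yl)silane
Conditions: i-Pr3SiCl, imidazole, DMF, rt
Reagents that add atoms: triisopropylsilyl chloride, CC(C)[Si](Cl)(C(C)C)C(C)C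
Why: Silyl ether protection removes the acidic phenol proton and installs a bulky, weakly coordinating group that should shield both neighbouring ring positions in the metalation that follows.

Step 3
Reactants: 4 (3-bromo-5-methoxyphenoxy)tri(propan-2-yl)silane; 5 benzyl chloroformate
Product: 7 benzyl 2-bromo-6-methoxy-4-[(triisopropylsilyl)oxy]benzoate, via ring B aryllithium 6 (not isolated)
Conditions: LiN(i-Pr)2 (1.1 equiv), THF, −78 °C, 1 h; then cannulated into 5 (1.5 equiv), THF, −78 °C to rt
Reagents that add atoms: none
Why: Directed ortho-metalation by the lithium amide should remove the most acidic ring hydrogen, the one flanked by Br and OMe (as in the known 2-lithiation of 3-bromoanisole), while the triisopropylsilyloxy group blocks its own neighbours, and the hindered aryllithium is acylated once by the chloroformate at low temperature before LiBr loss to an aryne can set in.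

Step 4
Reactants: 7 benzyl 2-bromo-6-methoxy-4-[(triisopropylsilyl)oxy]benzoate
Product: 8 benzyl 2-bromo-4-hydroxy-6-methoxybenzoate
Conditions: Bu4NF (1.1 equiv), AcOH (1.1 equiv), THF, 0 °C
Reagents that add atoms: none
Why: Fluoride-mediated desilylation buffered with acetic acid should free the phenol without touching the hindered benzyl ester or the aryl bromide.

Step 5
Reactants: 2 2-bromo-4,6-dimethoxybenzoic acid; 8 benzyl 2-bromo-4-hydroxy-6-methoxybenzoate
Product: 10 benzyl 2-bromo-4-[(2-bromo-4,6-dimethoxybenzoyl)oxy]-6-methoxybenzoate, via acyl chloride 9 (not isolated)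
Conditions: (COCl)2 (1.1 equiv), DMF (cat.), CH2Cl2, 0 °C to rt, volatiles removed; then 8, Et3N, DMAP (cat.), CH2Cl2, 0 °C to rt
Reagents that add atoms: none
Why: Conversion to the acyl chloride followed by DMAP-catalysed O-acylation (nucleophilic acyl substitution) should join the doubly ortho-substituted acid to the only free hydroxyl of 8, the acyl chloride being reactive enough to overcome the hindrance.

Step 6
Reactants: 11 1-bromoheptane
Product: 12 heptylzinc bromide (THF solution, titrated with I2 and used as such)
Conditions: Zn dust (1.5 equiv, activated with BrCH2CH2Br and Me3SiCl, cat.), LiCl (1 equiv), THF, 50 °C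
Reagents that add atoms: zinc, [Zn]
Why: Direct oxidative insertion of activated zinc into the primary C–Br bond, accelerated by LiCl, is a standard preparation of primary alkylzinc halides and gives a soluble reagent free of more basic organometallics.

Step 7
Reactants: 10 benzyl 2-bromo-4-[(2-bromo-4,6-dimethoxybenzoyl)oxy]-6-methoxybenzoate; 12 heptylzinc bromide (3 equiv)
Product: 15 benzyl 2-heptyl-4-[(2-heptyl-4,6-dimethoxybenzoyl)oxy]-6-methoxybenzoate, via ring B monoheptyl bromide 13 (not isolated), via ring A monoheptyl bromide 14 (not isolated)
Conditions: Pd(OAc)2 (5 mol %), SPhos (2-dicyclohexylphosphino-2′,6′-dimethoxybiphenyl, 10 mol %), THF, rt to 50 °C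
Reagents that add atoms: none
Why: Pd(OAc)2 is reduced by the organozinc to a zerovalent palladium–SPhos species, which inserts into an aryl C–Br bond (probably ring B first, the less electron-rich ring, giving 13, with 14 as the other order), takes the heptyl group from zinc by transmetalation and forms the aryl–heptyl bond by reductive elimination from divalent palladium; a second identical cycle at the remaining bromide brings both monoalkylated bromides to 15. The closest known reaction type is the Negishi coupling of primary alkylzinc halides with aryl bromides that carry an ortho carbonyl group, run in the presence of esters. No ring is closed and no stereocentre is created, so neither a mode of cyclisation nor a stereocontrol element is involved. Insertion must occur at C–Br and not at the acyl C–O bond of the aryl ester or the benzylic C–O bond; the weak C–Br bonds, each activated by an ortho ester carbonyl, the mild temperature and the depside carbonyl shielded by two ortho substituents should secure this. Reductive elimination must outrun beta-hydride elimination from the heptylpalladium intermediate, which the bulky, electron-rich biarylphosphine favours, and the alkylzinc halide is too weak a nucleophile to add to either ester. Because both positions receive the same chain, no selectivity between the two bromides is required.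

Step 8
Reactants: 15 benzyl 2-heptyl-4-[(2-heptyl-4,6-dimethoxybenzoyl)oxy]-6-methoxybenzoate
Product: 16 2-heptyl-4-[(2-heptyl-4,6-dimethoxybenzoyl)oxy]-6-methoxybenzoic acid
Conditions: H2 (1 atm), 10% palladium on carbon (Pd/C), EtOAc, rt
Reagents that add atoms: none
Why: Catalytic hydrogenolysis of the benzylic C–O bond should release the acid, while the aryl ester, the methyl ethers and the now halogen-free rings are inert under these conditions.

**Compound list**
1 | 2-bromo-4,6-dimethoxybenzaldehyde | COc1cc(OC)c(C=O)c(Br)c1 | starting material
2 | 2-bromo-4,6-dimethoxybenzoic acid | COc1cc(OC)c(C(=O)O)c(Br)c1 | intermediate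
3 | 3-bromo-5-methoxyphenol | COc1cc(O)cc(Br)c1 | starting material
4 | (3-bromo-5-methoxyphenoxy)tri(propan-2-yl)silane | COc1cc(O[Si](C(C)C)(C(C)C)C(C)C)cc(Br)c1 | intermediate
5 | benzyl chloroformate | O=C(Cl)OCc1ccccc1 | starting material
6 | {2-bromo-6-methoxy-4-[(triisopropylsilyl)oxy]phenyl}lithium | COc1cc(O[Si](C(C)C)(C(C)C)C(C)C)cc(Br)c1[Li] | intermediate (not isolated)
7 | benzyl 2-bromo-6-methoxy-4-[(triisopropylsilyl)oxy]benzoate | COc1cc(O[Si](C(C)C)(C(C)C)C(C)C)cc(Br)c1C(=O)OCc1ccccc1 | intermediate
8 | benzyl 2-bromo-4-hydroxy-6-methoxybenzoate | COc1cc(O)cc(Br)c1C(=O)OCc1ccccc1 | intermediate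
9 | 2-bromo-4,6-dimethoxybenzoyl chloride | COc1cc(OC)c(C(Cl)=O)c(Br)c1 | intermediate (not isolated)
10 | benzyl 2-bromo-4-[(2-bromo-4,6-dimethoxybenzoyl)oxy]-6-methoxybenzoate | COc1cc(OC)c(C(=O)Oc2cc(Br)c(C(=O)OCc3ccccc3)c(OC)c2)c(Br)c1 | intermediate
11 | 1-bromoheptane | CCCCCCCBr | starting material
12 | heptylzinc bromide | CCCCCCC[Zn]Br | intermediate
13 | benzyl 4-[(2-bromo-4,6-dimethoxybenzoyl)oxy]-2-heptyl-6-methoxybenzoate | CCCCCCCc1cc(OC(=O)c2c(Br)cc(OC)cc2OC)cc(OC)c1C(=O)OCc1ccccc1 | intermediate (not isolated)
14 | benzyl 2-bromo-4-[(2-heptyl-4,6-dimethoxybenzoyl)oxy]-6-methoxybenzoate | CCCCCCCc1cc(OC)cc(OC)c1C(=O)Oc1cc(Br)c(C(=O)OCc2ccccc2)c(OC)c1 | intermediate (not isolated)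
15 | benzyl 2-heptyl-4-[(2-heptyl-4,6-dimethoxybenzoyl)oxy]-6-methoxybenzoate | CCCCCCCc1cc(OC(=O)c2c(CCCCCCC)cc(OC)cc2OC)cc(OC)c1C(=O)OCc1ccccc1 | intermediate
16 | 2-heptyl-4-[(2-heptyl-4,6-dimethoxybenzoyl)oxy]-6-methoxybenzoic acid | CCCCCCCc1cc(OC(=O)c2c(CCCCCCC)cc(OC)cc2OC)cc(OC)c1C(=O)O | target

**Step count**
Total steps: 8.
Longest linear sequence: 6 steps (3 → 4 → 7 → 8 → 10 → 15 → 16; steps 2, 3, 4, 5, 7, 8).

**Steps most likely to fail**

Step 7. The second alkylation may stall at the monoheptyl bromides, or beta-hydride elimination from the heptylpalladium intermediate may lead to hydrodebromination. In that case the chains would be brought in as alkynes. Setting out from 10, twofold Sonogashira coupling with 1-heptyne (PdCl2(PPh3)2, CuI, Et3N, DMF, 70 °C) should give benzyl 2-(hept-1-yn-1-yl)-4-{[2-(hept-1-yn-1-yl)-4,6-dimethoxybenzoyl]oxy}-6-methoxybenzoate F1. Hydrogenation over palladium on carbon (H2, EtOAc, rt) would then saturate both triple bonds and cleave the benzyl ester in the same operation, so the route is rejoined at the target 16.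

Step 3. Deprotonation may occur next to the silyloxy group, the ortho-bromo aryllithium may lose LiBr to an aryne, or the aryllithium may add twice to the chloroformate. The carboxyl carbon would then be introduced by electrophilic substitution instead. Setting out from the free phenol 3, Vilsmeier–Haack formylation (POCl3, DMF, 0 °C to rt) is expected to attack mainly para to the hydroxyl group and give N-[(2-bromo-4-hydroxy-6-methoxyphenyl)methylidene]-N-methylmethanaminium chloride F2. Aqueous NaOAc work-up would hydrolyse it to 2-bromo-4-hydroxy-6-methoxybenzaldehyde F3, which is separated from ortho-formylated isomers. Pinnick oxidation (NaClO2, NaH2PO4, 2-methyl-2-butene) should give 2-bromo-4-hydroxy-6-methoxybenzoic acid F4. Selective alkylation of the carboxylate (benzyl bromide, KHCO3, DMF, rt) then comes back to the route at 8.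

Step 5. Acylation of the weakly nucleophilic phenol by the doubly ortho-substituted acyl chloride may be slow, with hydrolysis of the acyl chloride competing. The ester would then be formed under acidic mixed-anhydride activation. Setting out from acid 2, trifluoroacetic anhydride in toluene at rt should convert it into 2-bromo-4,6-dimethoxybenzoic trifluoroacetic anhydride F5. This acylium-type donor would acylate phenol 8 in the same flask, and the route is rejoined at 10.

**Further compounds**
F1 | step 7 | benzyl 2-(hept-1-yn-1-yl)-4-{[2-(hept-1-yn-1-yl)-4,6-dimethoxybenzoyl]oxy}-6-methoxybenzoate | CCCCCC#Cc1cc(OC(=O)c2c(C#CCCCCC)cc(OC)cc2OC)cc(OC)c1C(=O)OCc1ccccc1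
F2 | step 3 | N-[(2-bromo-4-hydroxy-6-methoxyphenyl)methylidene]-N-methylmethanaminium chloride | C[N+](C)=Cc1c(Br)cc(O)cc1OC.[Cl-]
F3 | step 3 | 2-bromo-4-hydroxy-6-methoxybenzaldehyde | COc1cc(O)cc(Br)c1C=O
F4 | step 3 | 2-bromo-4-hydroxy-6-methoxybenzoic acid | COc1cc(O)cc(Br)c1C(=O)O
F5 | step 5 | 2-bromo-4,6-dimethoxybenzoic trifluoroacetic anhydride | COc1cc(OC)c(C(=O)OC(=O)C(F)(F)F)c(Br)c1
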